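**Strategy**

Atoms are numbered in the order of the target SMILES; ring A is the cyclopentene C7–C9–C10–C11–C30 and ring B the cyclohexadiene C11–C12–C16–C27–C28–C30. Everything rests on cutting C28–C30: the C28 hydroxyl lies homoallylic to C10=C11 across the quaternary C30, the pattern left when a ring A allylboronate (boron on C10, alkene C11=C30) adds to a C28 aldehyde tethered through C11. This single allyl transfer closes ring B, creates C30 and C28 with their relative configuration and moves the alkene to C10=C11. Its precursor is a 2-cyclopentenyl pinacol boronate carrying at C11 the tetrasubstituted enoate C12(CO2Me)=C16 with the CH2CHO arm cis to ring A.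

Key step: step 27

Remark: Oxb stands for the 3,3-dimethyl-7-oxabicyclo[2.2.1]heptan-1-yl group whose CH–O bridgehead (C4 of the bicycle, C21) is S, as drawn in 5; TBS = tert-butyldimethylsilyl; Bpin = 4,4,5,5-tetramethyl-1,3,2-dioxaborolan-2-yl.
Remark: the geometry of C12=C16 is the same in 33, 34 and 35 (C27 arm cis to ring A); only the CIP descriptor changes, from Z in the primary alcohols to E in the aldehyde, so the key-step aldehyde 35 is the (2E) isomer.
Remark: the acid end of half-ester 9 is the one that is reduced, so its ester carbon becomes C30 and its acid carbon C4; this requires the R enantiomer.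
Remark: solutions of LiN(iPr)2, LiN(SiMe3)2 and BrZnCH2CO2Me are taken as preformed reagents.

**Route**

Step 1
Reactants: 1 3-methylbut-3-en-1-ol; 2 1-bromo-3-methylbut-2-ene
Product: 3 7-methyl-3-methylideneoct-6-en-1-ol
Conditions: n-BuLi (2.1 equiv), TMEDA, Et2O/hexane, 0 °C to rt; then 2, −78 °C to rt; H2O
Reagents that add atoms: none
Why: The alkoxide directs lithiation of the allylic methyl group to a dianion whose carbon terminus displaces the primary bromide of 2 (SN2 C-alkylation of an alkoxide-allyllithium dianion), and no stereocenter is formed.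

Step 2
Reactants: 3 7-methyl-3-methylideneoct-6-en-1-ol
Product: 4 5-[(2S)-3,3-dimethyloxiran-2-yl]-3-methylidenepentan-1-ol
Conditions: L-fructose-derived Shi ketone (0.3 equiv), KHSO5 (Oxone), K2CO3, Bu4NHSO4 (cat.), MeCN/CH2(OMe)2/aq. borate buffer, 0 °C
Reagents that add atoms: potassium peroxymonosulfate, [K+].[O-]S(=O)(=O)OO
Why: Shi epoxidation with the dioxirane of the L-fructose-derived ketone oxidises only the electron-rich trisubstituted alkene (1,1-disubstituted alkenes are poor substrates) and its spiro transition state should deliver the S epoxide carbon that becomes C21.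

Step 3
Reactants: 4 5-[(2S)-3,3-dimethyloxiran-2-yl]-3-methylidenepentan-1-ol
Product: 5 2-[(1R,4S)-3,3-dimethyl-7-oxabicyclo[2.2.1]heptan-1-yl]ethan-1-ol
Conditions: BF3·OEt2 (0.5 equiv), CH2Cl2, −78 to −20 °C
Reagents that add atoms: none
Why: In this Lewis acid epoxy-olefin cyclisation the methylidene carbon (C26) attacks the tertiary epoxide carbon (C23) to close the carbocycle and the oxygen on C21 then traps the tertiary C18 cation across the ring, so C21 keeps the configuration of 4 and the bridge leaves only one possible configuration at C18.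

Step 4
Reactants: 5 2-[(1R,4S)-3,3-dimethyl-7-oxabicyclo[2.2.1]heptan-1-yl]ethan-1-ol
Product: 6 2-Oxb-acetic acid
Conditions: TEMPO (0.2 equiv), PhI(OAc)2 (2.5 equiv), MeCN/H2O, rt
Reagents that add atoms: water, O
Why: Oxoammonium-mediated oxidation (TEMPO with PhI(OAc)2 in wet acetonitrile) takes the primary alcohol through the aldehyde hydrate to the acid while the ether bridge and both stereocenters are untouched.

Step 5
Reactants: 6 2-Oxb-acetic acid
Product: 8 N-methoxy-N-methyl-2-Oxb-acetamide, via acyl imidazole 7 (not isolated)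
Conditions: 1,1'-carbonyldiimidazole (1.2 equiv), CH2Cl2, rt; then MeNHOMe·HCl (1.5 equiv), rt
Reagents that add atoms: 1,1'-carbonyldiimidazole, O=C(n1ccnc1)n1ccnc1 (its imidazolyl group ends in 7 only); N,O-dimethylhydroxylamine hydrochloride, CNOC.Cl
Why: Amide coupling through the acyl imidazole gives the Weinreb amide, whose chelating N-methoxy group is needed for a clean single acylation in step 20.

Step 6
Reactants: 9 (3R)-5-methoxy-3-methyl-5-oxopentanoic acid
Product: 11 (4R)-4-methyloxan-2-one, via hydroxy ester 10 (not isolated)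
Conditions: BH3·SMe2 (1.1 equiv), THF, 0 °C to rt; MeOH; then TsOH (cat.), toluene, 60 °C
Reagents that add atoms: none
Why: Borane reduces the free carboxylic acid much faster than the methyl ester (chemoselective acid reduction) and acid-catalysed transesterification of 10 closes the six-membered lactone without touching the stereocenter.

Step 7
Reactants: 11 (4R)-4-methyloxan-2-one
Product: 12 (3S,4R)-3,4-dimethyloxan-2-one
Conditions: LiN(iPr)2 (1.1 equiv), THF, −78 °C; MeI
Reagents that add atoms: iodomethane, CI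
Why: Alkylation of the lactone lithium enolate with iodomethane should take place mainly trans to the C4 methyl group, but this center becomes planar again in step 8 so its ratio is irrelevant.

Step 8
Reactants: 12 (3S,4R)-3,4-dimethyloxan-2-one
Product: 13 (3S,4R)-3,4-dimethyl-3-(prop-2-en-1-yl)oxan-2-one
Conditions: LiN(iPr)2 (1.2 equiv), THF, −78 °C; allyl bromide, DMPU, −78 to −20 °C
Reagents that add atoms: 3-bromoprop-1-ene, C=CCBr
Why: The second enolate alkylation builds the quaternary C7 by 1,2-induction, the allyl bromide approaching the enolate face opposite the neighbouring ring methyl so that the allyl group (C9) ends trans and the C8 methyl cis to it.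

Step 9
Reactants: 13 (3S,4R)-3,4-dimethyl-3-(prop-2-en-1-yl)oxan-2-one
Product: 14 (3S,4R)-6-hydroxy-3,4-dimethyl-3-(prop-2-en-1-yl)hexan-2-one (in equilibrium with its cyclic hemiketal)
Conditions: MeLi (1.05 equiv), THF, −78 °C; AcOH, −78 °C
Reagents that add atoms: methyllithium, [Li]C
Why: Methyllithium adds once to the non-enolisable, hindered lactone carbonyl because the tetrahedral lithium alkoxide persists at −78 °C until the acidic quench (acyl substitution of a lactone to a methyl ketone), and this methyl becomes C11.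

Step 10
Reactants: 14 (3S,4R)-6-hydroxy-3,4-dimethyl-3-(prop-2-en-1-yl)hexan-2-one
Product: 15 (3R,4S)-3,4-dimethyl-5-oxo-4-(prop-2-en-1-yl)hexanoic acid
Conditions: TEMPO (0.2 equiv), PhI(OAc)2 (2.5 equiv), MeCN/aq. pH 7 buffer, rt
Reagents that add atoms: water, O
Why: The open hydroxy ketone form is oxidised at the primary alcohol to the carboxylic acid by the TEMPO/PhI(OAc)2 oxoammonium cycle, which spares the terminal alkene and the ketone.

Step 11
Reactants: 15 (3R,4S)-3,4-dimethyl-5-oxo-4-(prop-2-en-1-yl)hexanoic acid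
Product: 16 methyl (3R,4S)-3,4-dimethyl-5-oxo-4-(prop-2-en-1-yl)hexanoate
Conditions: Me3SiCHN2, toluene/MeOH, 0 °C
Reagents that add atoms: (trimethylsilyl)diazomethane, C[Si](C)(C)C=[N+]=[N-]
Why: Methyl ester formation with (trimethylsilyl)diazomethane in methanol is neutral and cannot enolise or epimerise anything.

Step 12
Reactants: 16 methyl (3R,4S)-3,4-dimethyl-5-oxo-4-(prop-2-en-1-yl)hexanoate
Product: 18 methyl (3R,4S)-3,4-dimethyl-5-oxo-4-(2-oxoethyl)hexanoate, via ozonide 17 (not isolated)
Conditions: O3, CH2Cl2, −78 °C; then PPh3, −78 °C to rt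
Reagents that add atoms: ozone, [O-][O+]=O
Why: Ozonolysis with reductive work-up cleaves the only alkene to the C10 aldehyde.

Step 13
Reactants: 18 methyl (3R,4S)-3,4-dimethyl-5-oxo-4-(2-oxoethyl)hexanoate
Product: 19 methyl (3R)-3-[(1S)-1-methyl-2-oxocyclopent-3-en-1-yl]butanoate
Conditions: NaOMe (0.3 equiv), MeOH, 0 °C to rt
Reagents that add atoms: none
Why: Intramolecular aldol condensation: the methyl ketone carbon C11 is the only enolisable position that can reach a carbonyl through a five-membered ring and the aldehyde is the better electrophile, so one cyclopentenone regioisomer is expected after loss of water.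

Step 14
Reactants: 19 methyl (3R)-3-[(1S)-1-methyl-2-oxocyclopent-3-en-1-yl]butanoate
Product: 20 methyl (3R)-3-[(1S)-2-hydroxy-1,2-dimethylcyclopent-3-en-1-yl]butanoate (both carbinol epimers)
Conditions: MeLi (1.3 equiv), CeCl3 (1.5 equiv), THF, −78 °C; H2O
Reagents that add atoms: methyllithium, [Li]C
Why: The organocerium reagent adds 1,2 to the enone carbonyl far faster than to the ester at −78 °C, mainly anti to the larger substituent on the adjacent quaternary carbon, and the carbinol center is erased in step 15.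

Step 15
Reactants: 20 methyl (3R)-3-[(1S)-2-hydroxy-1,2-dimethylcyclopent-3-en-1-yl]butanoate
Product: 21 methyl (3R)-3-[(1S)-1,2-dimethyl-4-oxocyclopent-2-en-1-yl]butanoate
Conditions: pyridinium chlorochromate C5H5NH[CrO3Cl] (2 equiv), 4 Å molecular sieves, CH2Cl2, rt
Reagents that add atoms: pyridinium chlorochromate, [O-][Cr](=O)(=O)Cl.c1cc[nH+]cc1
Why: Dauben–Babler oxidative transposition: the tertiary allylic chromate ester undergoes a [3,3] shift to C10 and is oxidised there, which moves the oxygen to C10 and the alkene to C11=C30.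

Step 16
Reactants: 21 methyl (3R)-3-[(1S)-1,2-dimethyl-4-oxocyclopent-2-en-1-yl]butanoate
Product: 23 methyl (3R)-3-[(1S)-3-bromo-1,2-dimethyl-4-oxocyclopent-2-en-1-yl]butanoate, via dibromide 22 (not isolated)
Conditions: Br2 (1.05 equiv), CH2Cl2, 0 °C; then Et3N (2 equiv), 0 °C to rt
Reagents that add atoms: bromine, BrBr
Why: Bromine adds across the enone double bond and triethylamine removes HBr from the dibromide (addition–elimination, E1cB) to leave bromine on C11 as the handle for the coupling in step 19.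

Step 17
Reactants: 23 methyl (3R)-3-[(1S)-3-bromo-1,2-dimethyl-4-oxocyclopent-2-en-1-yl]butanoate
Product: 24 methyl (3R)-3-[(1S,4S)-3-bromo-4-hydroxy-1,2-dimethylcyclopent-2-en-1-yl]butanoate
Conditions: (R)-2-methyl-CBS-oxazaborolidine (0.2 equiv), BH3·SMe2 (0.7 equiv), THF, −20 °C; MeOH
Reagents that add atoms: none
Why: Corey–Bakshi–Shibata reduction: with the bromoalkene arm as the large and C9H2 as the small ketone substituent the R catalyst should deliver hydride to the ring face that carries the C8 methyl, giving the S carbinol with OH trans to that methyl.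

Step 18
Reactants: 24 methyl (3R)-3-[(1S,4S)-3-bromo-4-hydroxy-1,2-dimethylcyclopent-2-en-1-yl]butanoate
Product: 25 methyl (3R)-3-[(1S,4S)-3-bromo-4-(TBS-oxy)-1,2-dimethylcyclopent-2-en-1-yl]butanoate
Conditions: TBSCl, imidazole, DMF, rt
Reagents that add atoms: tert-butyl(chloro)dimethylsilane, CC(C)(C)[Si](C)(C)Cl
Why: Silyl ether formation protects the alcohol, which would otherwise lactonise onto the ester introduced in step 19 or be acylated in step 20.

Step 19
Reactants: 25 methyl (3R)-3-[(1S,4S)-3-bromo-4-(TBS-oxy)-1,2-dimethylcyclopent-2-en-1-yl]butanoate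
Product: 26 methyl (3R)-3-[(1S,4S)-4-(TBS-oxy)-3-(2-methoxy-2-oxoethyl)-1,2-dimethylcyclopent-2-en-1-yl]butanoate
Conditions: BrZnCH2CO2Me (2 equiv, THF solution), Pd(P(t-Bu)3)2 (5 mol %), THF, 50 °C
Reagents that add atoms: bromo(2-methoxy-2-oxoethyl)zinc, COC(=O)C[Zn]Br
Why: Palladium-catalysed cross-coupling of the Reformatsky reagent with the vinyl bromide (Negishi-type coupling of a zinc ester enolate) installs C12 and C13 with the ring alkene and both stereocenters unchanged.

Step 20
Reactants: 26 methyl (3R)-3-[(1S,4S)-4-(TBS-oxy)-3-(2-methoxy-2-oxoethyl)-1,2-dimethylcyclopent-2-en-1-yl]butanoate; 8 N-methoxy-N-methyl-2-Oxb-acetamide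
Product: 27 methyl 2-[(3S,5S)-5-(TBS-oxy)-3-[(2R)-4-methoxy-4-oxobutan-2-yl]-2,3-dimethylcyclopent-1-en-1-yl]-3-oxo-4-Oxb-butanoate (C2 epimers and enol form)
Conditions: LiN(SiMe3)2 (1.15 equiv), THF, −78 °C; then 8, −78 to 0 °C; AcOH
Reagents that add atoms: none
Why: Crossed Claisen condensation: LiN(SiMe3)2 removes the C12 proton, which is the most acidic because the ester enolate is conjugated with the ring alkene, and the enolate adds once to the Weinreb amide through a chelated tetrahedral adduct that releases the ketone only on quench.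

Step 21
Reactants: 27 the β-keto ester of step 20
Product: 28 methyl (2E)-2-[(3S,5S)-5-(TBS-oxy)-3-[(2R)-4-methoxy-4-oxobutan-2-yl]-2,3-dimethylcyclopent-1-en-1-yl]-4-Oxb-3-(tosyloxy)but-2-enoate
Conditions: TsCl (1.5 equiv), N-methylimidazole (1.5 equiv), Et3N (1.5 equiv), CH2Cl2, 0 °C to rt
Reagents that add atoms: 4-methylbenzenesulfonyl chloride, Cc1ccc(cc1)S(Cl)(=O)=O
Why: Enol tosylation of the β-keto ester under amine-only (non-chelating) conditions: with no metal holding the enolate oxygen next to the ester carbonyl and with the bulky Oxb-methyl group turned away from ring A, sulfonylation should occur on the oxygen cis to ring A and give the E isomer.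

Step 22
Reactants: 28 the (2E)-enol tosylate of step 21
Product: 29 methyl (2E)-2-[(3S,5S)-5-(TBS-oxy)-3-[(2R)-4-methoxy-4-oxobutan-2-yl]-2,3-dimethylcyclopent-1-en-1-yl]-3-(Oxb-methyl)penta-2,4-dienoate
Conditions: CH2=CHBpin (1.5 equiv), Pd(OAc)2 (5 mol %), SPhos (10 mol %), K3PO4 (3 equiv), THF/H2O, 60 °C
Reagents that add atoms: 4,4,5,5-tetramethyl-2-vinyl-1,3,2-dioxaborolane, C=CB1OC(C)(C)C(C)(C)O1
Why: Suzuki–Miyaura coupling of the enol tosylate proceeds with retention of alkene geometry, so the vinyl group (C27–C28) takes the position cis to ring A.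

Step 23
Reactants: 29 the TBS-protected dienoate of step 22
Product: 30 methyl (2E)-2-[(3S,5S)-5-hydroxy-3-[(2R)-4-methoxy-4-oxobutan-2-yl]-2,3-dimethylcyclopent-1-en-1-yl]-3-(Oxb-methyl)penta-2,4-dienoate
Conditions: Bu4NF (1.5 equiv), AcOH (1.5 equiv), THF, 0 °C to rt
Reagents that add atoms: none
Why: Fluoride cleaves the silyl ether and acetic acid buffering keeps the liberated allylic alkoxide from attacking the nearby ester.

Step 24
Reactants: 30 the allylic alcohol of step 23
Product: 31 methyl (2E)-2-[(3S,5S)-5-(methoxycarbonyloxy)-3-[(2R)-4-methoxy-4-oxobutan-2-yl]-2,3-dimethylcyclopent-1-en-1-yl]-3-(Oxb-methyl)penta-2,4-dienoate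
Conditions: ClCO2Me (3 equiv), pyridine, DMAP (cat.), CH2Cl2, 0 °C
Reagents that add atoms: methyl chloroformate, COC(=O)Cl
Why: Acylation with methyl chloroformate turns the allylic alcohol into the carbonate leaving group with retention at C10.

Step 25
Reactants: 31 the allylic carbonate of step 24
Product: 33 methyl (2Z)-5-hydroxy-2-[(3S,5S)-5-(methoxycarbonyloxy)-3-[(2R)-4-methoxy-4-oxobutan-2-yl]-2,3-dimethylcyclopent-1-en-1-yl]-3-(Oxb-methyl)pent-2-enoate, via alkylborane 32 (not isolated)
Conditions: 9-BBN (1.5 equiv), THF, 0 °C to rt; then NaOAc (aq.), H2O2, 0 °C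
Reagents that add atoms: 9-borabicyclo[3.3.1]nonane, B1C2CCCC1CCC2 (its atoms end in 32 only); hydrogen peroxide, OO
Why: 9-BBN hydroborates only the monosubstituted alkene and places boron on the terminal carbon (anti-Markovnikov hydroboration), and buffered peroxide oxidation gives the primary alcohol without harming the carbonate or the esters.

Step 26
Reactants: 33 the hydroxy carbonate of step 25
Product: 34 methyl (2Z)-5-hydroxy-2-[(3S,5R)-3-[(2R)-4-methoxy-4-oxobutan-2-yl]-2,3-dimethyl-5-Bpin-cyclopent-1-en-1-yl]-3-(Oxb-methyl)pent-2-enoate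
Conditions: B2pin2 (1.2 equiv), Pd2(dba)3 (2.5 mol %), DMSO, 50 °C
Reagents that add atoms: bis(pinacolato)diboron, CC1(C)OB(OC1(C)C)B1OC(C)(C)C(C)(C)O1
Why: Miyaura-type palladium-catalysed borylation of the allylic carbonate: zerovalent palladium ionises the carbonate with inversion, B2pin2 transmetalates onto the palladium methoxide and reductive elimination at the less hindered terminus C10 delivers boron from the palladium face, so the net inversion puts boron cis to the C8 methyl.

Step 27
Reactants: 34 the hydroxy allylboronate of step 26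
Product: 37 methyl (1S,7R,7aS)-7-hydroxy-1-[(2R)-4-methoxy-4-oxobutan-2-yl]-1,7a-dimethyl-5-(Oxb-methyl)-2,6,7,7a-tetrahydro-1H-indene-4-carboxylate, via aldehyde 35 (not isolated), via borate ester 36 (not isolated)
Conditions: Dess–Martin periodinane (1.5 equiv), NaHCO3 (5 equiv), CH2Cl2 (0.01 M), 0 °C to rt; then aq. Na2S2O3/NaHCO3
Reagents that add atoms: none
Why: Oxidation of the primary alcohol gives the (2E) aldehyde 35, in which the carbonyl oxygen coordinates to boron and the allyl unit hands C30 to the carbonyl carbon C28 within a closed chair-like array (B, O, C28, C30, C11, C10) on the ring A face that holds boron (suprafacial SE2'), leaving borate 36 that is hydrolysed on work-up. The closest known reactions are the intramolecular allylborations of oxo-substituted allylboronates and the additions of γ,γ-disubstituted allylboronates that build quaternary carbons, with the tether on the central allyl carbon as in a type 2 carbonyl-ene cyclisation. Ring B closes by a 6-exo-trig attack on the carbonyl, the C11=C30 bond lying inside the new ring and reappearing as C10=C11. C30 is set by the C10 stereocenter, because boron cis to the C8 methyl brings C28 onto that same face, and C28 is set by the cyclic transition state, in which the oxygen has to reach boron above ring A and so ends anti to the C31 methyl. The step needs γ-attack and ring closure to outrun enolisation or conjugation of the β,γ-unsaturated aldehyde; the closed transition state, the placement of the C27 arm cis to ring A, the buffered non-basic oxidant and high dilution should secure this.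

Step 28
Reactants: 37 the dimethyl ester of step 27
Product: 38 (3R)-3-[(1S,7R,7aS)-4-carboxy-7-hydroxy-1,7a-dimethyl-5-{[(1S,4S)-3,3-dimethyl-7-oxabicyclo[2.2.1]heptan-1-yl]methyl}-2,6,7,7a-tetrahydro-1H-inden-1-yl]butanoic acid
Conditions: LiOH·H2O (10 equiv), THF/MeOH/H2O, 45 °C; then 1 M HCl to pH 3
Reagents that add atoms: lithium hydroxide, [Li+].[OH-]
Why: Saponification of both methyl esters (acyl–oxygen cleavage by hydroxide) should leave the stereocenters alone because none is alpha to a carbonyl group.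

**Compound list**

1 | 3-methylbut-3-en-1-ol | CC(=C)CCO | starting material
2 | 1-bromo-3-methylbut-2-ene | CC(C)=CCBr | starting material
3 | 7-methyl-3-methylideneoct-6-en-1-ol | CC(C)=CCCC(=C)CCO | intermediate
4 | 5-[(2S)-3,3-dimethyloxiran-2-yl]-3-methylidenepentan-1-ol | CC1(C)O[C@H]1CCC(=C)CCO | intermediate
5 | 2-[(1R,4S)-3,3-dimethyl-7-oxabicyclo[2.2.1]heptan-1-yl]ethan-1-ol | OCC[C@]12CC[C@H](O1)C(C)(C)C2 | intermediate
6 | 2-Oxb-acetic acid | OC(=O)C[C@]12CC[C@H](O1)C(C)(C)C2 | intermediate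
7 | 1-(imidazol-1-yl)-2-Oxb-ethan-1-one | O=C(C[C@]12CC[C@H](O1)C(C)(C)C2)n1ccnc1 | intermediate
8 | N-methoxy-N-methyl-2-Oxb-acetamide | CON(C)C(=O)C[C@]12CC[C@H](O1)C(C)(C)C2 | intermediate
9 | (3R)-5-methoxy-3-methyl-5-oxopentanoic acid | C[C@@H](CC(=O)OC)CC(=O)O | starting material
10 | methyl (3R)-5-hydroxy-3-methylpentanoate | C[C@@H](CC(=O)OC)CCO | intermediate
11 | (4R)-4-methyloxan-2-one | C[C@@H]1CCOC(=O)C1 | intermediate
12 | (3S,4R)-3,4-dimethyloxan-2-one | C[C@@H]1CCOC(=O)[C@H]1C | intermediate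
13 | (3S,4R)-3,4-dimethyl-3-(prop-2-en-1-yl)oxan-2-one | C[C@@H]1CCOC(=O)[C@@]1(C)CC=C | intermediate
14 | (3S,4R)-6-hydroxy-3,4-dimethyl-3-(prop-2-en-1-yl)hexan-2-one | C[C@H](CCO)[C@](C)(CC=C)C(C)=O | intermediate
15 | (3R,4S)-3,4-dimethyl-5-oxo-4-(prop-2-en-1-yl)hexanoic acid | C[C@H](CC(=O)O)[C@](C)(CC=C)C(C)=O | intermediate
16 | methyl (3R,4S)-3,4-dimethyl-5-oxo-4-(prop-2-en-1-yl)hexanoate | C[C@H](CC(=O)OC)[C@](C)(CC=C)C(C)=O | intermediate
17 | methyl (3R,4S)-3,4-dimethyl-5-oxo-4-(1,2,4-trioxolan-3-ylmethyl)hexanoate | C[C@H](CC(=O)OC)[C@](C)(CC1OCOO1)C(C)=O | intermediate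
18 | methyl (3R,4S)-3,4-dimethyl-5-oxo-4-(2-oxoethyl)hexanoate | C[C@H](CC(=O)OC)[C@](C)(CC=O)C(C)=O | intermediate
19 | methyl (3R)-3-[(1S)-1-methyl-2-oxocyclopent-3-en-1-yl]butanoate | C[C@H](CC(=O)OC)[C@]1(C)CC=CC1=O | intermediate
20 | methyl (3R)-3-[(1S)-2-hydroxy-1,2-dimethylcyclopent-3-en-1-yl]butanoate, both carbinol epimers | C[C@H](CC(=O)OC)[C@]1(C)CC=CC1(C)O | intermediate
21 | methyl (3R)-3-[(1S)-1,2-dimethyl-4-oxocyclopent-2-en-1-yl]butanoate | C[C@H](CC(=O)OC)[C@]1(C)CC(=O)C=C1C | intermediate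
22 | methyl (3R)-3-[(1S)-2,3-dibromo-1,2-dimethyl-4-oxocyclopentyl]butanoate, new centers undefined | C[C@H](CC(=O)OC)[C@]1(C)CC(=O)C(Br)C1(C)Br | intermediate
23 | methyl (3R)-3-[(1S)-3-bromo-1,2-dimethyl-4-oxocyclopent-2-en-1-yl]butanoate | C[C@H](CC(=O)OC)[C@]1(C)CC(=O)C(Br)=C1C | intermediate
24 | methyl (3R)-3-[(1S,4S)-3-bromo-4-hydroxy-1,2-dimethylcyclopent-2-en-1-yl]butanoate | C[C@H](CC(=O)OC)[C@]1(C)C[C@H](O)C(Br)=C1C | intermediate
25 | methyl (3R)-3-[(1S,4S)-3-bromo-4-(TBS-oxy)-1,2-dimethylcyclopent-2-en-1-yl]butanoate | C[C@H](CC(=O)OC)[C@]1(C)C[C@H](O[Si](C)(C)C(C)(C)C)C(Br)=C1C | intermediate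
26 | methyl (3R)-3-[(1S,4S)-4-(TBS-oxy)-3-(2-methoxy-2-oxoethyl)-1,2-dimethylcyclopent-2-en-1-yl]butanoate | C[C@H](CC(=O)OC)[C@]1(C)C[C@H](O[Si](C)(C)C(C)(C)C)C(CC(=O)OC)=C1C | intermediate
27 | methyl 2-[(3S,5S)-5-(TBS-oxy)-3-[(2R)-4-methoxy-4-oxobutan-2-yl]-2,3-dimethylcyclopent-1-en-1-yl]-3-oxo-4-Oxb-butanoate, C2 epimers | C[C@H](CC(=O)OC)[C@]1(C)C[C@H](O[Si](C)(C)C(C)(C)C)C(=C1C)C(C(=O)OC)C(=O)C[C@]23CC[C@H](O2)C(C)(C)C3 | intermediate
28 | methyl (2E)-2-[(3S,5S)-5-(TBS-oxy)-3-[(2R)-4-methoxy-4-oxobutan-2-yl]-2,3-dimethylcyclopent-1-en-1-yl]-4-Oxb-3-(tosyloxy)but-2-enoate | C[C@H](CC(=O)OC)[C@]1(C)C[C@H](O[Si](C)(C)C(C)(C)C)C(=C1C)/C(C(=O)OC)=C(/C[C@]23CC[C@H](O2)C(C)(C)C3)OS(=O)(=O)c4ccc(C)cc4 | intermediate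
29 | methyl (2E)-2-[(3S,5S)-5-(TBS-oxy)-3-[(2R)-4-methoxy-4-oxobutan-2-yl]-2,3-dimethylcyclopent-1-en-1-yl]-3-(Oxb-methyl)penta-2,4-dienoate | C[C@H](CC(=O)OC)[C@]1(C)C[C@H](O[Si](C)(C)C(C)(C)C)C(=C1C)/C(C(=O)OC)=C(/C[C@]23CC[C@H](O2)C(C)(C)C3)C=C | intermediate
30 | methyl (2E)-2-[(3S,5S)-5-hydroxy-3-[(2R)-4-methoxy-4-oxobutan-2-yl]-2,3-dimethylcyclopent-1-en-1-yl]-3-(Oxb-methyl)penta-2,4-dienoate | C[C@H](CC(=O)OC)[C@]1(C)C[C@H](O)C(=C1C)/C(C(=O)OC)=C(/C[C@]23CC[C@H](O2)C(C)(C)C3)C=C | intermediate
31 | methyl (2E)-2-[(3S,5S)-5-(methoxycarbonyloxy)-3-[(2R)-4-methoxy-4-oxobutan-2-yl]-2,3-dimethylcyclopent-1-en-1-yl]-3-(Oxb-methyl)penta-2,4-dienoate | C[C@H](CC(=O)OC)[C@]1(C)C[C@H](OC(=O)OC)C(=C1C)/C(C(=O)OC)=C(/C[C@]23CC[C@H](O2)C(C)(C)C3)C=C | intermediate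
32 | methyl (2Z)-5-(9-borabicyclo[3.3.1]nonan-9-yl)-2-[(3S,5S)-5-(methoxycarbonyloxy)-3-[(2R)-4-methoxy-4-oxobutan-2-yl]-2,3-dimethylcyclopent-1-en-1-yl]-3-(Oxb-methyl)pent-2-enoate | C[C@H](CC(=O)OC)[C@]1(C)C[C@H](OC(=O)OC)C(=C1C)/C(C(=O)OC)=C(/C[C@]23CC[C@H](O2)C(C)(C)C3)CCB4C5CCCC4CCC5 | intermediate
33 | methyl (2Z)-5-hydroxy-2-[(3S,5S)-5-(methoxycarbonyloxy)-3-[(2R)-4-methoxy-4-oxobutan-2-yl]-2,3-dimethylcyclopent-1-en-1-yl]-3-(Oxb-methyl)pent-2-enoate | C[C@H](CC(=O)OC)[C@]1(C)C[C@H](OC(=O)OC)C(=C1C)/C(C(=O)OC)=C(/C[C@]23CC[C@H](O2)C(C)(C)C3)CCO | intermediate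
34 | methyl (2Z)-5-hydroxy-2-[(3S,5R)-3-[(2R)-4-methoxy-4-oxobutan-2-yl]-2,3-dimethyl-5-Bpin-cyclopent-1-en-1-yl]-3-(Oxb-methyl)pent-2-enoate | C[C@H](CC(=O)OC)[C@]1(C)C[C@@H](B2OC(C)(C)C(C)(C)O2)C(=C1C)/C(C(=O)OC)=C(/C[C@]34CC[C@H](O3)C(C)(C)C4)CCO | intermediate
35 | methyl (2E)-2-[(3S,5R)-3-[(2R)-4-methoxy-4-oxobutan-2-yl]-2,3-dimethyl-5-Bpin-cyclopent-1-en-1-yl]-3-(Oxb-methyl)-5-oxopent-2-enoate | C[C@H](CC(=O)OC)[C@]1(C)C[C@@H](B2OC(C)(C)C(C)(C)O2)C(=C1C)/C(C(=O)OC)=C(/C[C@]34CC[C@H](O3)C(C)(C)C4)CC=O | intermediate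
36 | O-Bpin borate ester of 37 at the C28 oxygen | C[C@H](CC(=O)OC)[C@]1(C)CC=C2C(C(=O)OC)=C(C[C@]34CC[C@H](O3)C(C)(C)C4)C[C@@H](OB5OC(C)(C)C(C)(C)O5)[C@]21C | intermediate
37 | methyl (1S,7R,7aS)-7-hydroxy-1-[(2R)-4-methoxy-4-oxobutan-2-yl]-1,7a-dimethyl-5-(Oxb-methyl)-2,6,7,7a-tetrahydro-1H-indene-4-carboxylate | C[C@H](CC(=O)OC)[C@]1(C)CC=C2C(C(=O)OC)=C(C[C@]34CC[C@H](O3)C(C)(C)C4)C[C@@H](O)[C@]21C | intermediate
38 | (3R)-3-[(1S,7R,7aS)-4-carboxy-7-hydroxy-1,7a-dimethyl-5-{[(1S,4S)-3,3-dimethyl-7-oxabicyclo[2.2.1]heptan-1-yl]methyl}-2,6,7,7a-tetrahydro-1H-inden-1-yl]butanoic acid | C[C@H](CC(=O)O)[C@]1(C)CC=C2C(C(=O)O)=C(C[C@]34CC[C@H](O3)C(C)(C)C4)C[C@@H](O)[C@]21C | target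

**Step count and risks**

Total step count: 28 (steps 1–5 for the oxabicycle fragment, steps 6–28 for the main line). Longest linear sequence: 23 steps, from 9 to 38 (steps 6–28).

The three steps most likely to fail:

Step 27. The aldehyde 35 may enolise or slide into conjugation faster than the crowded, bridged allyl transfer takes place, or the boronate may be protonated by the acetic acid that the oxidant releases. The fallback sets out from 34 and returns at 37. Compound 34 is treated with KHF2 in MeOH/H2O to give the potassium trifluoroborate alcohol F1, which is oxidised with Dess–Martin periodinane to the trifluoroborate aldehyde F2. The trifluoroborate should stay unreactive until BF3·OEt2 is added at −78 °C; the allyldifluoroborane formed in the flask is far more Lewis acidic and should cyclise through the same closed transition state at low temperature, and aqueous work-up then gives 37.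

Step 26. β-Hydride elimination from the hindered π-allyl palladium intermediate to a cyclopentadiene, or loss of the C10 configuration by palladium exchange, may compete with boron transfer. The fallback sets out from 33 and returns at 37 without any allylboronate. Compound 33 is oxidised with Dess–Martin periodinane to the aldehyde carbonate F3, which is treated with Pd(PPh3)4 (cat.) and InI in THF. Reductive transmetalation of the π-allyl palladium species gives an allylindium reagent that should add to the C28 aldehyde at C30 through a cyclic transition state from the less hindered ring A face (umpolung Barbier-type cyclisation).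

Step 20. The hindered ester enolate may add too slowly to the neopentyl-like Weinreb amide, so that proton transfer or breakdown of the amide takes over. The fallback sets out from 5 and 26 and returns at 27. Alcohol 5 is oxidised with Dess–Martin periodinane to the aldehyde F4; the lithium enolate of 26 (LiN(SiMe3)2, THF, −78 °C) adds to F4 in an aldol addition to give the β-hydroxy ester F5 as a mixture of diastereomers, and oxidation of F5 with Dess–Martin periodinane gives 27.

**Further compounds**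

F1 | step 27 | potassium trifluoroborate alcohol, the BF3K analogue of 34 | C[C@H](CC(=O)OC)[C@]1(C)C[C@@H]([B-](F)(F)F)C(=C1C)/C(C(=O)OC)=C(/C[C@]23CC[C@H](O2)C(C)(C)C3)CCO.[K+]
F2 | step 27 | potassium trifluoroborate aldehyde, the BF3K analogue of 35 | C[C@H](CC(=O)OC)[C@]1(C)C[C@@H]([B-](F)(F)F)C(=C1C)/C(C(=O)OC)=C(/C[C@]23CC[C@H](O2)C(C)(C)C3)CC=O.[K+]
F3 | step 26 | aldehyde carbonate, the C28 aldehyde of 33 | C[C@H](CC(=O)OC)[C@]1(C)C[C@H](OC(=O)OC)C(=C1C)/C(C(=O)OC)=C(/C[C@]23CC[C@H](O2)C(C)(C)C3)CC=O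
F4 | step 20 | 2-Oxb-acetaldehyde | O=CC[C@]12CC[C@H](O1)C(C)(C)C2
F5 | step 20 | methyl 2-[(3S,5S)-5-(TBS-oxy)-3-[(2R)-4-methoxy-4-oxobutan-2-yl]-2,3-dimethylcyclopent-1-en-1-yl]-3-hydroxy-4-Oxb-butanoate, diastereomer mixture | C[C@H](CC(=O)OC)[C@]1(C)C[C@H](O[Si](C)(C)C(C)(C)C)C(=C1C)C(C(=O)OC)C(O)C[C@]23CC[C@H](O2)C(C)(C)C3
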